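A small charge of precatalyst, 1.00% of the substrate, goes into this flask: by the candidate steps, substrate and partner add to give target and some isomer, and a catalyst formed from the precatalyst turns target into isomer.

| flask | substrate | partner | precatalyst | remark | time |
|---|---|---|---|---|---|
| Wednesday's | 0.50 M | 0.27 M | 5 mM | run made earlier |  |
| Saturday's | 0.50 M | 0.60 M | 5 mM | run made earlier |  |
| Sunday's | 0.50 M | 0.40 M | 2.5 mM | run made earlier |  |
| flask | 0.50 M | 0.400 M | 5.0 mM |  | 4.0 min |

| run | time / min | target / % | isomer of the product / % | substrate / % |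
|---|---|---|---|---|
| Wednesday's | 0.333 | 7.4 | 1.8 | 91.0 |
| Wednesday's | 0.667 | 11.8 | 2.7 | 85.4 |
| Wednesday's | 1.00 | 13.9 | 3.9 | 82.1 |
| Wednesday's | 1.33 | 14.9 | 5.2 | 80.4 |
| Wednesday's | 1.50 | 15.1 | 5.1 | 79.6 |
| Wednesday's | 2.00 | 14.4 | 7.4 | 77.2 |
| Wednesday's | 2.50 | 13.5 | 10.5 | 75.9 |
| Saturday's | 0.167 | 8.5 | 0.9 | 89.7 |
| Saturday's | 0.333 | 14.5 | 2.7 | 82.2 |
| Saturday's | 0.667 | 21.0 | 4.6 | 74.0 |
| Saturday's | 1.00 | 23.2 | 7.0 | 69.4 |
| Saturday's | 1.33 | 24.6 | 8.5 | 66.7 |
| Saturday's | 2.00 | 23.1 | 12.3 | 63.9 |
| Saturday's | 2.50 | 20.2 | 16.1 | 63.3 |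
| Sunday's | 0.500 | 13.4 | 2.9 | 83.9 |
| Sunday's | 1.00 | 19.2 | 4.5 | 76.4 |
| Sunday's | 1.33 | 19.8 | 5.9 | 73.8 |
| Sunday's | 2.00 | 20.2 | 8.1 | 71.4 |
| Sunday's | 2.50 | 19.3 | 9.2 | 71.0 |

(readings scatter by 0.3 percentage points)

* ratio of target to isomer of the product at 2.5 s
* ratio of target to isomer of the product at 25 s
* ratio of target to isomer of the product at 4.0 min

- candidate steps: substrate + partner <-> target; substrate + partner <-> isomer of the product; target + catalyst <-> isomer of the product + catalyst; 2 partner -> self-condensation product; catalyst + target -> catalyst + over-reaction product; precatalyst -> catalyst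

I ordered the processes by time. First comes the addition. Sunday's run shares this flask's partner charge and lost 16.1% of its substrate within 0.500 min. At 2.5 s the target-to-isomer ratio should be that of the two additions. Saturday's reading at 0.333 min gives 5.37. Its earlier isomer reading, 0.9%, carries a scatter of 0.3 percentage points, so I kept the later one.

Next comes the conversion of target. Saturday's late readings gave 0.290 min⁻¹. This is the drain, isomer gained per minute over target present, a pseudo-first-order constant. Wednesday, with Saturday's precatalyst charge and less partner, gave 0.319 min⁻¹. Sunday, with half the precatalyst, gave 0.144 min⁻¹, so I scaled the drain with the precatalyst charge and kept Saturday's value for this flask. Its time, 3.45 min, is longer than the 0.500 min of Sunday's substrate loss, so I expected target to build first and fall later.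

Between Wednesday and Saturday I put this flask's target at 2.00 min near 17.8%. There I reckoned the drain to remove 0.0516 min⁻¹ of the substrate charge, while Sunday's substrate readings fell by 0.00800 min⁻¹ from 2.00 min to 2.50 min, which is less. So I let target simply decay, to 9.98% at 4.0 min. Taking Sunday's substrate loss at 2.50 min, 29.0%, as the total of target and isomer, my ratio was 0.525.

The forecast said 7.5, 5 and 0.57, the last reached “With addition nearly stopped”.

The flask gave 5.26, 4.73 and 0.523.

    substrate + partner ⇌ target (K = 3.76 M⁻¹, k = 0.0189 M⁻¹ s⁻¹)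
    substrate + partner ⇌ isomer of the product (K = 326 M⁻¹, k = 0.00357 M⁻¹ s⁻¹)
    target + catalyst ⇌ isomer of the product + catalyst, rate k3*[catalyst]*[target] forward; the back reaction follows from the equilibrium constant (k = 3.72 M⁻¹ s⁻¹)
    2 partner → self-condensation product (k = 0.0197 M⁻¹ s⁻¹)
    catalyst + target → catalyst + over-reaction product (k = 0.445 M⁻¹ s⁻¹)
    precatalyst → catalyst (k = 0.00173 s⁻¹)

The neighbouring flask held 0.0020 M of precatalyst, with all else as in the recipe. Scaled to that charge, the drain becomes 0.116 min⁻¹. I started from Sunday's target reading of 19.3% at 2.50 min; Sunday shares the partner charge and held 2.5 mM of precatalyst. Over the remaining 1.50 min, my reckoning took that down to 16.2% of the substrate charge. The neighbouring flask held 15.7% target and 14.1% isomer at 4.00 min, a ratio of 1.11.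

(The runs were computed on assumed constants, noise included.)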